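Take the 4 questions below for the flask charged with 2.0 M of first end groups and 2.00 M of solid second end groups.

| flask | first end groups | solid second end groups | remark | time |
|---|---|---|---|---|
| Sunday's | 1.3 M | 2 M | run made earlier |  |
| Saturday's | 3 M | 2 M | run made earlier |  |
| Tuesday's | 2 M | 3 M | run made earlier |  |
| flask | 2.0 M | 2.00 M |  | 40 min |

- Sunday's (time / min: links / %, first end groups / %): 2.50: 6, 96; 4.00: 6, 93; 6.00: 11, 89; 10.0: 14, 83; 15.0: 22, 82; 20.0: 22, 79; 30.0: 31, 71
- Saturday's (time / min: links / %, first end groups / %): 5.00: 1, 96; 10.0: 10, 97; 15.0: 7, 92; 20.0: 11, 90; 25.0: 14, 87; 30.0: 18, 86
- Tuesday's (time / min: links / %, first end groups / %): 2.50: 2, 97; 5.00: 5, 90; 10.0: 7, 93; 15.0: 14, 87; 30.0: 24, 79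

(scatter of a reading: 2 percentage points)

- the links standing at 40 min, as a percentage of the first end groups charged
- concentration of second end groups in solution at 4.0 min, in percent of saturation
- the change that raises the amount of links at 40 min, in percent of the first end groups charged most ("none" if none brings more than 2 percentage points) (maple / cedar / none)
- amount of links at 40 min, in percent of the first end groups charged, after maple

- solid, in amounts per volume of the solution: solid second end groups
- the numbers in the tables scatter with a standard deviation of 2 percentage points
- candidate steps: first end groups + second end groups <-> links + by-product; solid second end groups <-> second end groups; first end groups -> decomposition product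
- at the start none of the solid second end groups is in solution

Turn the percentages into concentrations so that the runs can be compared. At 30.0 min, Sunday's run stands at c(links) = 0.403 M, and at 30.0 min, Saturday's run stands at 0.540 M. The charge rose by a factor of 2.31, the links by 1.34.

Now go to logarithms. Define the apparent order n as the slope of the common logarithm of c(links) against that of the charged first end groups, at equal time and equal solid: n = 0.350.

Object that this rests on two readings. Carry their scatter through the logarithms: it gives ±0.154, and n stays less than first order.

Object next that Tuesday's run carried more solid. Scale Sunday's run to 2 M with n: this gives 0.469 M. Tuesday's reading at 30.0 min is 0.480 M, and the gap is smaller than the scatter of that reading, 0.0400 M.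

Object last that the asked time lies later. Read the time slope from Tuesday's run, m = 0.778, and extend. Commit to 29.3% links for the flask, and note that the scatter of the two readings behind m gives it ±0.239.

The forecast gave 30%, 26%, maple and 55%, saying: “That points to mixed dissolution and reaction control”.

The flask gives 25.5% links at 40 min, 1.66% of saturation at 4.0 min, and maple as the better change, worth 12 percentage points against 6 points for cedar, with 37.6% links after it.

    first end groups + second end groups ⇌ links + by-product (K = 1.10, k = 0.0900 M⁻¹ s⁻¹)
    solid second end groups ⇌ second end groups, rate k2*(cs2 - [second end groups]) while solid is left; crystals form when [second end groups] > cs2 (solubility = 0.300 M, k = 0.00120 s⁻¹)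
    first end groups → decomposition product (k = 5.90 × 10⁻⁷ s⁻¹)

My reckoning stands 3.8 points above the flask. Carry n to the neighbour flask, charged with 0.50 M of first end groups, all else held. Start from the 0.509 M of links in the flask and scale by the charge ratio raised to n: this gives 0.313 M, or 62.6% of the neighbour's charge. The neighbour flask stands at 50.8%, which is 0.254 M of links, so its slope from the flask is 0.501.

The numbers in the tables were generated by integration for an exercise; noise was put on by code.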